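**Plan**

1. The retrosynthesis first cuts the two malonate ester C–O bonds, then the C11–C12 bond of each labdane half (sulfone alkylation). This leaves a drimane core and a five-carbon (E)-allylic bromide.
2. The enabling feature lies in ring B: C8 carries a methyl group and an oxygen and sits 1,4 to the ring-fusion carbon C5. Tying C8 to C5 through that oxygen gives a 7-oxanorbornene, which is a 2-methylfuran (C5–C6–C7–C8 plus O) added across a C9=C10 alkene.
3. C5–C10 and C8–C9 are therefore cut together (intramolecular furan Diels–Alder), opening rings A and B at once to an acyclic furyl enal. The furan–C4 bond is cut last (Friedel–Crafts hydroarylation of methyl geranate).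
4. Forward: chain assembly (3 steps), rings A and B in one cycloaddition, aldehyde reduction, C5–O bridge opening, C11 sulfone, hydrogenation, side-chain alkylation, desulfonylation, and double esterification of malonic acid.
5. Stereochemistry: C8, C9 and C10 come from the cycloaddition (E enal, exo tether, endo iminium; absolute sense from the chiral imidazolidinone). The 5α-hydrogen comes from hydrogenation directed by the 8α-hydroxyl. The 13E geometry comes from SeO2 oxidation of the E-methyl group of a prenyl ether.
6. Labdane numbering is used for all bicyclic compounds: C1–C10 decalin, ring A = C1–C5/C10, ring B = C5–C10, C11 on C9, C17 = methyl on C8, C18/C19 on C4, C20 = methyl on C10.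

Key step: step 4

Assumptions: methyl (2E)-geranate is bought as the geometrically pure E ester; the (2S,5S) catalyst antipode is assigned from the usual face-shielding model of 5-benzylimidazolidinone iminium ions (benzyl group over one face of the s-trans (E)-iminium ion).

**Route**

Step 1
Reactants: 1 methyl (2E)-3,7-dimethylocta-2,6-dienoate (methyl geranate); 2 2-methylfuran
Product: 3 methyl (2E)-3,7-dimethyl-7-(5-methylfuran-2-yl)oct-2-enoate
Conditions: 2 (6 equiv), dry Amberlyst-15 (sulfonic acid resin), CH2Cl2, 0 °C to rt
Reagents that add atoms: none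
Why: Friedel–Crafts hydroarylation: protonation of the electron-rich isopropylidene alkene gives the tertiary cation (future C4), which the free α-position of 2-methylfuran should capture, while the conjugated enoate alkene is neither basic nor nucleophilic and keeps its E geometry.

Step 2
Reactants: 3 methyl (2E)-3,7-dimethyl-7-(5-methylfuran-2-yl)oct-2-enoate
Product: 4 (2E)-3,7-dimethyl-7-(5-methylfuran-2-yl)oct-2-en-1-ol
Conditions: DIBAL-H (2.2 equiv), CH2Cl2, −78 °C; aq. potassium sodium tartrate
Reagents that add atoms: none
Why: 1,2-reduction of an enoate by an aluminium hydride gives the allylic alcohol without touching the alkene geometry or the furan.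

Step 3
Reactants: 4 (2E)-3,7-dimethyl-7-(5-methylfuran-2-yl)oct-2-en-1-ol
Product: 5 (2E)-3,7-dimethyl-7-(5-methylfuran-2-yl)oct-2-enal
Conditions: activated MnO2 (10 equiv), CH2Cl2, rt
Reagents that add atoms: none
Why: allylic oxidation with MnO2 is neutral and selective for the allylic alcohol, so the E enal should form without isomerisation and without attack on the furan.

Step 4
Reactants: 5 (2E)-3,7-dimethyl-7-(5-methylfuran-2-yl)oct-2-enal
Product: 7 5α,8α-epoxydrim-6-en-11-al (9α-H, 10β-methyl, formyl group on the β face anti to the oxygen bridge), via iminium ion 6 (not isolated)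
Conditions: (2S,5S)-5-benzyl-2-tert-butyl-3-methylimidazolidin-4-one·CF3CO2H (20 mol %), MeCN/H2O 95:5, −20 °C; cold aqueous work-up, crude 7 used at once
Reagents that add atoms: none
Why: Proposed new method: the enal condenses with the secondary amine salt to an (E)-configured α,β-unsaturated iminium ion whose lowered LUMO is attacked by the electron-rich 2,5-dialkylfuran (diene C5–C6–C7–C8) in a concerted but asynchronous [4+2] addition across C9=C10, and hydrolysis frees aldehyde 7 and the amine; the closest known reactions are thermal or Lewis-acid-promoted intramolecular Diels–Alder reactions of furans and imidazolidinone-catalysed intramolecular Diels–Alder reactions of trienals. Ring A closes by the C5–C10 bond with the four-carbon tether C1–C4 lying exo (six-membered, fused mode, helped by the gem-dimethyl group at C4), and ring B closes as the cyclohexene ring of the 7-oxanorbornene through the C5–C10 and C8–C9 bonds. C9 and C10 are related by suprafacial addition to the E alkene (C11 and the C10 methyl stay cis), while C5 and C8 follow from the exo tether and the endo iminium, which put the oxygen bridge anti to C11 and to the C10 methyl, that is on the α face. The absolute sense is set by the benzyl arm of the catalyst, which covers one face of the iminium ion so that the furan adds to the other. The step needs endo/exo and π-facial selectivity: the s-cis-locked furan, the E geometry and the short tether leave a single relative arrangement, and the catalyst chooses the enantiotopic face. Because the C5–C10 bond joins two fully substituted carbons and furan adducts can revert, the reaction is run cold and crude 7 is reduced at once in step 5.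

Step 5
Reactants: 7 5α,8α-epoxydrim-6-en-11-al
Product: 8 5α,8α-epoxydrim-6-en-11-ol
Conditions: NaBH4, MeOH, −40 to 0 °C
Reagents that add atoms: none
Why: borohydride reduction of the aldehyde removes the activating carbonyl group, which should shut down both cycloreversion and β-elimination of the bridging oxygen through the C9 enol; no stereocentre is formed or touched.

Step 6
Reactants: 8 5α,8α-epoxydrim-6-en-11-ol
Product: 9 drim-5-ene-8α,11-diol
Conditions: LiAlH4 (3 equiv), THF, 66 °C; aqueous work-up
Reagents that add atoms: none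
Why: alkoxide-directed SN2′ reductive ring opening (hydroalumination with β-alkoxide elimination): the C11 alkoxyaluminate sits on the endo (β) face directly below C7 and should deliver hydride there, the double bond shifts to C5=C6 and the anti-disposed C5–O bond breaks, so the oxygen stays on C8 with its α configuration.

Step 7
Reactants: 9 drim-5-ene-8α,11-diol
Product: 10 11-(phenylsulfanyl)drim-5-en-8α-ol
Conditions: PhSSPh (1.5 equiv), PBu3 (1.5 equiv), pyridine, 60 °C
Reagents that add atoms: diphenyl disulfide c1ccccc1SSc1ccccc1
Why: Hata thioetherification: the primary C11 alcohol forms an alkoxyphosphonium ion that thiophenolate displaces by SN2, while the tertiary 8α-hydroxyl cannot react.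

Step 8
Reactants: 10 11-(phenylsulfanyl)drim-5-en-8α-ol
Product: 11 11-(phenylsulfonyl)drim-5-en-8α-ol
Conditions: (NH4)6Mo7O24·4H2O (10 mol %), 30% H2O2, EtOH, 0 °C to rt
Reagents that add atoms: hydrogen peroxide OO
Why: molybdate-catalysed peroxide oxidation of a sulfide to the sulfone is much faster than epoxidation of the shielded trisubstituted C5=C6 alkene.

Step 9
Reactants: 11 11-(phenylsulfonyl)drim-5-en-8α-ol
Product: 12 11-(phenylsulfonyl)-5α-driman-8α-ol (5α-H, 8α-OH, 9α-H, 10β-methyl)
Conditions: H2 (10 bar), [Ir(cod)(PCy3)(py)]PF6 (10 mol %), CH2Cl2, rt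
Reagents that add atoms: none
Why: hydroxyl-directed homogeneous hydrogenation: the cationic iridium complex should bind the pseudoaxial 8α-hydroxyl (the former bridge oxygen) and add H2 to C5=C6 from the α face, which is also the face not blocked by the C10 methyl group, giving the 5α-hydrogen of the trans-decalin.

Step 10
Reactants: 13 3-methylbut-2-en-1-ol (prenol)
Product: 14 tert-butyldimethyl[(3-methylbut-2-en-1-yl)oxy]silane
Conditions: TBSCl, imidazole, DMF, rt
Reagents that add atoms: tert-butyldimethylsilyl chloride CC(C)(C)[Si](C)(C)Cl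
Why: silyl ether formation on a primary alcohol under imidazole catalysis is routine and masks the future C15 oxygen.

Step 11
Reactants: 14 tert-butyldimethyl[(3-methylbut-2-en-1-yl)oxy]silane
Product: 15 (2E)-4-[(tert-butyldimethylsilyl)oxy]-2-methylbut-2-en-1-ol
Conditions: SeO2 (0.5 equiv), t-BuOOH (3 equiv), CH2Cl2, rt
Reagents that add atoms: selenium dioxide O=[Se]=O (oxygen carrier), tert-butyl hydroperoxide CC(C)(C)OO (terminal oxygen source)
Why: SeO2 allylic oxidation (ene reaction followed by [2,3]-sigmatropic shift) attacks the E-methyl group of a gem-dimethyl alkene, which should set the E geometry of the later C13=C14 bond.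

Step 12
Reactants: 15 (2E)-4-[(tert-butyldimethylsilyl)oxy]-2-methylbut-2-en-1-ol
Product: 16 {[(2E)-4-bromo-3-methylbut-2-en-1-yl]oxy}(tert-butyl)dimethylsilane
Conditions: CBr4, PPh3, 2,6-lutidine, CH2Cl2, 0 °C
Reagents that add atoms: carbon tetrabromide BrC(Br)(Br)Br
Why: Appel bromination displaces the primary alkoxyphosphonium ion by SN2 at the unhindered carbon, so neither allylic transposition nor loss of the E geometry or of the silyl ether is expected.

Step 13
Reactants: 12 11-(phenylsulfonyl)-5α-driman-8α-ol; 16 {[(2E)-4-bromo-3-methylbut-2-en-1-yl]oxy}(tert-butyl)dimethylsilane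
Product: 17 (13E)-15-[(tert-butyldimethylsilyl)oxy]-11-(phenylsulfonyl)labd-13-en-8α-ol (both C11 epimers)
Conditions: n-BuLi (2.2 equiv), THF/DMPU, −78 °C; then 16, −78 to −20 °C
Reagents that add atoms: none
Why: Julia-type alkylation: the O,C-dianion reacts at the α-sulfonyl carbanion with the primary allylic bromide by SN2 to form C11–C12, and the new C11 centre forms as a mixture that is erased in step 14.

Step 14
Reactants: 17 (13E)-15-[(tert-butyldimethylsilyl)oxy]-11-(phenylsulfonyl)labd-13-en-8α-ol
Product: 18 (13E)-15-[(tert-butyldimethylsilyl)oxy]labd-13-en-8α-ol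
Conditions: 6% Na/Hg, Na2HPO4, MeOH/THF, −20 to 0 °C
Reagents that add atoms: none
Why: reductive desulfonylation by electron transfer from sodium amalgam; the sulfone is homoallylic, so the C11 intermediate is not allylic and the C13=C14 position and geometry should be kept, and the buffer protects the silyl ether.

Step 15
Reactants: 18 (13E)-15-[(tert-butyldimethylsilyl)oxy]labd-13-en-8α-ol
Product: 19 (13E)-labd-13-ene-8α,15-diol [(5S,8R,9R,10S)]
Conditions: TBAF, THF, 0 °C to rt
Reagents that add atoms: none
Why: fluoride-induced cleavage of the silyl ether frees the primary allylic alcohol under conditions that leave the tertiary alcohol and the alkene alone.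

Step 16
Reactants: 19 (13E)-labd-13-ene-8α,15-diol (2 equiv); 20 malonic acid
Product: 21 bis[(13E)-8α-hydroxylabd-13-en-15-yl] malonate (target)
Conditions: 20 (0.5 equiv), DCC (1.1 equiv), DMAP (10 mol %), CH2Cl2, 0 °C to rt
Reagents that add atoms: none
Why: Steglich esterification acylates only the primary allylic hydroxyl, the hindered tertiary 8α-hydroxyl being inert, so two molecules of 19 should be joined through the two carboxyl groups of malonic acid.

**Compound list**

1 | methyl (2E)-3,7-dimethylocta-2,6-dienoate (methyl geranate) | COC(=O)/C=C(\C)CCC=C(C)C | starting material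
2 | 2-methylfuran | Cc1ccco1 | starting material
3 | methyl (2E)-3,7-dimethyl-7-(5-methylfuran-2-yl)oct-2-enoate | COC(=O)/C=C(\C)CCCC(C)(C)c1ccc(C)o1 | intermediate
4 | (2E)-3,7-dimethyl-7-(5-methylfuran-2-yl)oct-2-en-1-ol | OC/C=C(\C)CCCC(C)(C)c1ccc(C)o1 | intermediate
5 | (2E)-3,7-dimethyl-7-(5-methylfuran-2-yl)oct-2-enal | Cc1ccc(o1)C(C)(C)CCC/C(C)=C/C=O | intermediate
6 | iminium trifluoroacetate of 5 with (2S,5S)-5-benzyl-2-tert-butyl-3-methylimidazolidin-4-one | Cc1ccc(o1)C(C)(C)CCC/C(C)=C/C=[N+]1/[C@H](C(C)(C)C)N(C)C(=O)[C@@H]1Cc1ccccc1.[O-]C(=O)C(F)(F)F | intermediate (not isolated)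
7 | 5α,8α-epoxydrim-6-en-11-al | O=C[C@@H]1[C@@]2(C)CCCC(C)(C)[C@@]32C=C[C@@]1(C)O3 | intermediate
8 | 5α,8α-epoxydrim-6-en-11-ol | OC[C@@H]1[C@@]2(C)CCCC(C)(C)[C@@]32C=C[C@@]1(C)O3 | intermediate
9 | drim-5-ene-8α,11-diol | OC[C@@H]1[C@@]2(C)CCCC(C)(C)C2=CC[C@@]1(C)O | intermediate
10 | 11-(phenylsulfanyl)drim-5-en-8α-ol | c1ccccc1SC[C@@H]1[C@@]2(C)CCCC(C)(C)C2=CC[C@@]1(C)O | intermediate
11 | 11-(phenylsulfonyl)drim-5-en-8α-ol | O=S(=O)(c1ccccc1)C[C@@H]1[C@@]2(C)CCCC(C)(C)C2=CC[C@@]1(C)O | intermediate
12 | 11-(phenylsulfonyl)-5α-driman-8α-ol | O=S(=O)(c1ccccc1)C[C@@H]1[C@@]2(C)CCCC(C)(C)[C@@H]2CC[C@@]1(C)O | intermediate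
13 | 3-methylbut-2-en-1-ol (prenol) | CC(C)=CCO | starting material
14 | tert-butyldimethyl[(3-methylbut-2-en-1-yl)oxy]silane | CC(C)=CCO[Si](C)(C)C(C)(C)C | intermediate
15 | (2E)-4-[(tert-butyldimethylsilyl)oxy]-2-methylbut-2-en-1-ol | OC/C(C)=C/CO[Si](C)(C)C(C)(C)C | intermediate
16 | {[(2E)-4-bromo-3-methylbut-2-en-1-yl]oxy}(tert-butyl)dimethylsilane | BrC/C(C)=C/CO[Si](C)(C)C(C)(C)C | intermediate
17 | (13E)-15-[(tert-butyldimethylsilyl)oxy]-11-(phenylsulfonyl)labd-13-en-8α-ol, C11 epimers | O=S(=O)(c1ccccc1)C(C/C(C)=C/CO[Si](C)(C)C(C)(C)C)[C@@H]1[C@@]2(C)CCCC(C)(C)[C@@H]2CC[C@@]1(C)O | intermediate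
18 | (13E)-15-[(tert-butyldimethylsilyl)oxy]labd-13-en-8α-ol | CC(C)(C)[Si](C)(C)OC/C=C(\C)CC[C@@H]1[C@@]2(C)CCCC(C)(C)[C@@H]2CC[C@@]1(C)O | intermediate
19 | (13E)-labd-13-ene-8α,15-diol | OC/C=C(\C)CC[C@@H]1[C@@]2(C)CCCC(C)(C)[C@@H]2CC[C@@]1(C)O | intermediate
20 | malonic acid | OC(=O)CC(=O)O | starting material
21 | bis[(13E)-8α-hydroxylabd-13-en-15-yl] malonate | C/C(=C\COC(=O)CC(=O)OC/C=C(\C)CC[C@@H]1[C@@]2(C)CCCC(C)(C)[C@@H]2CC[C@@]1(C)O)CC[C@@H]1[C@@]2(C)CCCC(C)(C)[C@@H]2CC[C@@]1(C)O | target

**Count and risks**

Total step count: 16. Longest linear sequence: 13 steps (steps 1–9 and 13–16); steps 10–12 make the side-chain bromide.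

Steps most likely to fail:

Step 4. Three things may go wrong:
- the cycloaddition equilibrium may not favour the congested adduct;
- the iminium ion of the β,β-disubstituted enal may form too slowly;
- E/Z scrambling through the dienamine would erode the C9/C10 relationship, and facial control may be poor.

The fallback uses known chemistry, leaves the route at ester 3 and rejoins it at alcohol 8, replacing steps 4 and 5. Saponification (LiOH, THF/MeOH/H2O) gives (2E)-3,7-dimethyl-7-(5-methylfuran-2-yl)oct-2-enoic acid F1. PivCl and Et3N convert it into (2E)-3,7-dimethyl-7-(5-methylfuran-2-yl)oct-2-enoic pivalic anhydride F2. This acylates (S)-4-benzyloxazolidin-2-one (LiCl, Et3N, THF) to (4S)-4-benzyl-3-[(2E)-3,7-dimethyl-7-(5-methylfuran-2-yl)oct-2-enoyl]oxazolidin-2-one F3. Me2AlCl (1.5 equiv, CH2Cl2, −78 to −30 °C) promotes the Lewis-acid intramolecular furan Diels–Alder reaction of the chelated s-cis imide, whose benzyl group covers the face opposite to the furan, giving (4S)-4-benzyl-3-(5α,8α-epoxydrim-6-en-11-oyl)oxazolidin-2-one F4. LiBH4 (THF/MeOH, 0 °C) then removes the auxiliary reductively and delivers 8.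

Step 6. Hydride may not be transferred to the unactivated alkene, or an undirected pathway may break the C8–O bond instead of the C5–O bond. The fallback goes from 8 directly to 9 by ionic reduction (Et3SiH, BF3·OEt2, CH2Cl2, −78 °C). The Lewis acid should ionise the more strained C5–O bond, since C5 lies between the quaternary carbons C4 and C10, to the C5–C6–C7 allyl cation. The silane then adds hydride at the secondary, less hindered terminus C7. No compound outside the list is made (F0).

Step 1. Acid-induced oligomerisation of the furan, reversible dealkylation or cation–alkene cyclisation may outrun the intermolecular Friedel–Crafts capture. The fallback goes from 1 back to 3. Markovnikov hydrochlorination of the isopropylidene alkene (HCl in Et2O, −30 °C) gives methyl (2E)-7-chloro-3,7-dimethyloct-2-enoate F5. This is ionised with ZnCl2·OEt2 at −60 °C in CH2Cl2 in the presence of excess 2 and 2,6-di-tert-butylpyridine, so that the tertiary cation is generated by a Lewis acid under aprotic, buffered conditions.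

**Further compounds**

F1 | step 4 | (2E)-3,7-dimethyl-7-(5-methylfuran-2-yl)oct-2-enoic acid | Cc1ccc(o1)C(C)(C)CCC/C(C)=C/C(=O)O
F2 | step 4 | (2E)-3,7-dimethyl-7-(5-methylfuran-2-yl)oct-2-enoic pivalic anhydride | Cc1ccc(o1)C(C)(C)CCC/C(C)=C/C(=O)OC(=O)C(C)(C)C
F3 | step 4 | (4S)-4-benzyl-3-[(2E)-3,7-dimethyl-7-(5-methylfuran-2-yl)oct-2-enoyl]oxazolidin-2-one | Cc1ccc(o1)C(C)(C)CCC/C(C)=C/C(=O)N1[C@@H](Cc2ccccc2)COC1=O
F4 | step 4 | (4S)-4-benzyl-3-(5α,8α-epoxydrim-6-en-11-oyl)oxazolidin-2-one | O=C([C@@H]1[C@@]2(C)CCCC(C)(C)[C@@]32C=C[C@@]1(C)O3)N1[C@@H](Cc2ccccc2)COC1=O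
F0 | step 6 | none | none
F5 | step 1 | methyl (2E)-7-chloro-3,7-dimethyloct-2-enoate | COC(=O)/C=C(\C)CCCC(C)(C)Cl
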